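## Retrosynthetic overview

1. The last bond is the enol-ester C–O bond: the lithium (E)-ylidene tetronate is O-acylated with 15-methylhexadecanoyl chloride in the flask in which the ring is closed.
2. The butenolide is the only ring made and it is formed last, by Lacey–Dieckmann closure (ring C3–C4 bond) of an acyclic (E)-enol propanoate, so the exocyclic alkene geometry is fixed before the ring exists.
3. The (E)-enol ester C=C comes from a cis-selective (Still–Gennari-type) Horner–Wadsworth–Emmons reaction of an α-propanoyloxy phosphonoacetate with the (S)-α-methyl aldehyde.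
4. The aldehyde comes from (E,E)-farnesyl acetate (terminal SeO2 oxidation, then Ru–BINAP hydrogenation to set the stereocentre) and furan-3-ylmethanol (copper-catalysed Grignard displacement of the allylic acetate); the furan ring is carried through intact.

Assumption: the SMILES is read as E at the exocyclic alkene (side chain cis to the acyloxy-bearing ring carbon) and S at the methyl stereocentre; 1, 4, 10 and 15 are bought; the (S)-BINAP ligand in step 2 is chosen by analogy with geraniol → (R)-citronellol and would be swapped for its antipode if 3 proved to be 11R.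

## Route

Step 1
Reactants: 1 (2E,6E)-3,7,11-trimethyldodeca-2,6,10-trien-1-yl acetate ((E,E)-farnesyl acetate)
Product: 2 (2E,6E,10E)-12-hydroxy-3,7,11-trimethyldodeca-2,6,10-trien-1-yl acetate
Conditions: SeO2 (cat.), t-BuOOH, salicylic acid (cat.), CH2Cl2, 20 °C
Reagents that add atoms: tert-butyl hydroperoxide, CC(C)(C)OO (oxygen relayed through catalytic selenium dioxide, O=[Se]=O)
Why: Riley–Sharpless allylic oxidation (ene reaction then [2,3]-sigmatropic shift) hydroxylates the E-methyl of the terminal trisubstituted alkene and so gives the 10E allylic alcohol, while the allylic acetate deactivates the 2,3-alkene.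

Step 2
Reactants: 2 (2E,6E,10E)-12-hydroxy-3,7,11-trimethyldodeca-2,6,10-trien-1-yl acetate
Product: 3 (2E,6E,11S)-12-hydroxy-3,7,11-trimethyldodeca-2,6-dien-1-yl acetate
Conditions: H2 (90 atm), Ru(OAc)2[(S)-BINAP] (1 mol%), MeOH, 20 °C
Reagents that add atoms: none
Why: Noyori hydroxyl-directed asymmetric hydrogenation reduces only the alkene of the free allylic alcohol, and the (S)-BINAP–Ru alkoxide chelate delivers H2 to the face that makes C-11 (the only stereocentre of the target) S; the isolated and acetate-bearing trisubstituted alkenes are inert.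

Step 3
Reactants: 4 furan-3-ylmethanol
Product: 5 3-(chloromethyl)furan
Conditions: SOCl2, pyridine, Et2O, 0 °C
Reagents that add atoms: thionyl chloride, O=S(Cl)Cl
Why: Chlorodehydroxylation through the chlorosulfite; pyridine buffers the HCl so the acid-sensitive furan survives.

Step 4
Reactants: 3 (2E,6E,11S)-12-hydroxy-3,7,11-trimethyldodeca-2,6-dien-1-yl acetate; 5 3-(chloromethyl)furan
Product: 8 (2S,6E,10E)-13-(furan-3-yl)-2,6,10-trimethyltrideca-6,10-dien-1-ol, via (furan-3-ylmethyl)magnesium chloride 6 (not isolated), via chloromagnesium alkoxide 7 (not isolated)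
Conditions: 5, Mg, THF, 0 °C (2.3 equiv of 6); add to 3 with Li2CuCl4 (5 mol%), THF, −20 → 0 °C; aq. NH4Cl
Reagents that add atoms: none
Why: Kochi/Fouquet–Schlosser copper-catalysed Grignard coupling, in which the first equivalent only deprotonates the alcohol and the catalytic cuprate then displaces the primary allylic acetate at the α-carbon (SN2) with retention of the E-alkene; the stereocentre is not touched.

Step 5
Reactants: 8 (2S,6E,10E)-13-(furan-3-yl)-2,6,10-trimethyltrideca-6,10-dien-1-ol
Product: 9 (2S,6E,10E)-13-(furan-3-yl)-2,6,10-trimethyltrideca-6,10-dienal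
Conditions: PhI(OAc)2, TEMPO (10 mol%), CH2Cl2, 0 → 20 °C; used crude at once
Reagents that add atoms: none
Why: Oxoammonium (TEMPO/BAIB) oxidation of the primary alcohol under near-neutral conditions, which does not epimerise the α-methyl aldehyde and leaves the furan and alkenes alone.

Step 6
Reactants: 10 methyl 2-[bis(2,2,2-trifluoroethoxy)phosphoryl]acetate
Product: 11 methyl 2-[bis(2,2,2-trifluoroethoxy)phosphoryl]-2-diazoacetate
Conditions: 4-AcNHC6H4SO2N3, DBU, MeCN, 0 °C
Reagents that add atoms: 4-acetamidobenzenesulfonyl azide, CC(=O)Nc1ccc(cc1)S(=O)(=O)N=[N+]=[N-]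
Why: Regitz diazo transfer onto the doubly activated methylene of the phosphonoacetate.

Step 7
Reactants: 11 methyl 2-[bis(2,2,2-trifluoroethoxy)phosphoryl]-2-diazoacetate
Product: 12 methyl 2-[bis(2,2,2-trifluoroethoxy)phosphoryl]-2-(propanoyloxy)acetate (racemic)
Conditions: EtCO2H, Rh2(OAc)4 (1 mol%), CH2Cl2, 40 °C
Reagents that add atoms: propanoic acid, CCC(=O)O
Why: Rhodium-carbenoid O–H insertion into the carboxylic acid installs the propanoyloxy group that later supplies the ring oxygen, C-2 and C-3 with its methyl.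

Step 8
Reactants: 9 (2S,6E,10E)-13-(furan-3-yl)-2,6,10-trimethyltrideca-6,10-dienal; 12 methyl 2-[bis(2,2,2-trifluoroethoxy)phosphoryl]-2-(propanoyloxy)acetate
Product: 14 methyl (2E,4S,8E,12E)-15-(furan-3-yl)-4,8,12-trimethyl-2-(propanoyloxy)pentadeca-2,8,12-trienoate, via potassium phosphonate carbanion 13 (not isolated)
Conditions: 12 (1.2 equiv), KHMDS, 18-crown-6, THF, −78 °C; then 9, −78 °C; NH4Cl quench at −78 °C
Reagents that add atoms: none
Why: Proposed new method: Still–Gennari-type Horner–Wadsworth–Emmons olefination, in which the electron-poor bis(trifluoroethyl) phosphonate collapses the first-formed adduct faster than it reverts, so the kinetic adduct places the aldehyde chain cis to CO2Me and trans to the propanoyloxy group (2E), as is known for the α-H, α-methyl and α-bromo reagents (closest known reaction: E-selective HWE synthesis of α-bromoacrylates); the preformed, weakly basic anion does not epimerise C-4 at −78 °C.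

Step 9
Reactants: 15 15-methylhexadecanoic acid
Product: 16 15-methylhexadecanoyl chloride
Conditions: (COCl)2, DMF (cat.), CH2Cl2, 0 → 20 °C; evaporate
Reagents that add atoms: oxalyl chloride, O=C(Cl)C(Cl)=O
Why: Vilsmeier-catalysed conversion of the acid into its chloride.

Step 10
Reactants: 14 methyl (2E,4S,8E,12E)-15-(furan-3-yl)-4,8,12-trimethyl-2-(propanoyloxy)pentadeca-2,8,12-trienoate; 16 15-methylhexadecanoyl chloride
Product: 18 (2E)-2-[(2S,6E,10E)-13-(furan-3-yl)-2,6,10-trimethyltrideca-6,10-dien-1-ylidene]-4-methyl-5-oxo-2,5-dihydrofuran-3-yl 15-methylhexadecanoate, via lithium tetronate 17 (not isolated)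
Conditions: LiHMDS (1.1 equiv), THF, −78 → −20 °C; evaporate cold; 16 (1.05 equiv), CH2Cl2, −20 → 0 °C; pH 7 buffer
Reagents that add atoms: none
Why: Lacey–Dieckmann condensation of the propanoate enolate onto the neighbouring methyl ester closes the butenolide without touching the enol-ester C=C, so the 2E geometry of 14 becomes the E exocyclic alkene (allylic strain holds the C–H of the stereocentre in the alkene plane, where it is not acidic), and the tetronate is then O-acylated at O-4 by the acid chloride in the manner used for tetronic acid enol esters.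

## Compound list

1 | (2E,6E)-3,7,11-trimethyldodeca-2,6,10-trien-1-yl acetate | CC(C)=CCC/C(C)=C/CC/C(C)=C/COC(C)=O | starting material
2 | (2E,6E,10E)-12-hydroxy-3,7,11-trimethyldodeca-2,6,10-trien-1-yl acetate | OC/C(C)=C/CC/C(C)=C/CC/C(C)=C/COC(C)=O | intermediate
3 | (2E,6E,11S)-12-hydroxy-3,7,11-trimethyldodeca-2,6-dien-1-yl acetate | OC[C@@H](C)CCC/C(C)=C/CC/C(C)=C/COC(C)=O | intermediate
4 | furan-3-ylmethanol | OCc1ccoc1 | starting material
5 | 3-(chloromethyl)furan | ClCc1ccoc1 | intermediate
6 | (furan-3-ylmethyl)magnesium chloride | Cl[Mg]Cc1ccoc1 | intermediate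
7 | chloromagnesium alkoxide of 3 | Cl[Mg]OC[C@@H](C)CCC/C(C)=C/CC/C(C)=C/COC(C)=O | intermediate
8 | (2S,6E,10E)-13-(furan-3-yl)-2,6,10-trimethyltrideca-6,10-dien-1-ol | OC[C@@H](C)CCC/C(C)=C/CC/C(C)=C/CCc1ccoc1 | intermediate
9 | (2S,6E,10E)-13-(furan-3-yl)-2,6,10-trimethyltrideca-6,10-dienal | O=C[C@@H](C)CCC/C(C)=C/CC/C(C)=C/CCc1ccoc1 | intermediate
10 | methyl 2-[bis(2,2,2-trifluoroethoxy)phosphoryl]acetate | COC(=O)CP(=O)(OCC(F)(F)F)OCC(F)(F)F | starting material
11 | methyl 2-[bis(2,2,2-trifluoroethoxy)phosphoryl]-2-diazoacetate | COC(=O)C(=[N+]=[N-])P(=O)(OCC(F)(F)F)OCC(F)(F)F | intermediate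
12 | methyl 2-[bis(2,2,2-trifluoroethoxy)phosphoryl]-2-(propanoyloxy)acetate (racemic) | CCC(=O)OC(C(=O)OC)P(=O)(OCC(F)(F)F)OCC(F)(F)F | intermediate
13 | potassium carbanion of 12 | [K+].CCC(=O)O[C-](C(=O)OC)P(=O)(OCC(F)(F)F)OCC(F)(F)F | intermediate
14 | methyl (2E,4S,8E,12E)-15-(furan-3-yl)-4,8,12-trimethyl-2-(propanoyloxy)pentadeca-2,8,12-trienoate | COC(=O)/C(OC(=O)CC)=C\[C@@H](C)CCC/C(C)=C/CC/C(C)=C/CCc1ccoc1 | intermediate
15 | 15-methylhexadecanoic acid | CC(C)CCCCCCCCCCCCCC(=O)O | starting material
16 | 15-methylhexadecanoyl chloride | CC(C)CCCCCCCCCCCCCC(=O)Cl | intermediate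
17 | lithium (2E)-2-[(2S,6E,10E)-13-(furan-3-yl)-2,6,10-trimethyltrideca-6,10-dien-1-ylidene]-4-methyl-5-oxo-2,5-dihydrofuran-3-olate | CC1=C([O-])/C(=C\[C@@H](C)CCC/C(C)=C/CC/C(C)=C/CCc2ccoc2)OC1=O.[Li+] | intermediate
18 | (2E)-2-[(2S,6E,10E)-13-(furan-3-yl)-2,6,10-trimethyltrideca-6,10-dien-1-ylidene]-4-methyl-5-oxo-2,5-dihydrofuran-3-yl 15-methylhexadecanoate | CC1=C(OC(=O)CCCCCCCCCCCCCC(C)C)/C(=C\[C@@H](C)CCC/C(C)=C/CC/C(C)=C/CCc2ccoc2)OC1=O | target

## Step count and risks

Total step count: 10. Longest linear sequence: 6 steps (1, 2, 4, 5, 8, 10).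

The three steps most likely to fail:

Step 8. The cis-to-ester preference has not been shown for an α-acyloxy bis(trifluoroethyl) phosphonate, and a poor ratio would give the unwanted Z enol ester. The fallback sets out from 9 and olefinates with methyl bromo[bis(2,2,2-trifluoroethoxy)phosphoryl]acetate (t-BuOK, 18-crown-6, THF, −78 °C), a reagent with an established preference for placing the aldehyde chain cis to the ester, to give methyl (2E,4S,8E,12E)-2-bromo-15-(furan-3-yl)-4,8,12-trimethylpentadeca-2,8,12-trienoate F1. A copper-catalysed vinylic C–O coupling of F1 with potassium propanoate (CuI, 1,10-phenanthroline, toluene, 80 °C; retention at the alkene) then comes back to the route at 14.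

Step 10. The propanoate enolate of an enol ester may fragment to methylketene or the base may deprotonate at the stereocentre, and the in-flask acylation may suffer from the methanol released. The fallback sets out from 14, runs the ring closure on its own under alkoxide conditions (t-BuOK, t-BuOH–THF, 0 °C; citric acid work-up) and isolates the free tetronic acid (5E)-5-[(2S,6E,10E)-13-(furan-3-yl)-2,6,10-trimethyltrideca-6,10-dien-1-ylidene]-4-hydroxy-3-methylfuran-2(5H)-one F2. Carbodiimide coupling of F2 with the acid 15 itself (DCC, DMAP cat., CH2Cl2, 0 °C) comes back at 18 without the acid chloride 16.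

Step 4. The benzylic-type Grignard may add to the acetate carbonyl or attack in the SN2′ sense. The fallback reverses the polarity: it sets out from 3 and exchanges acetate for sulfinate (PhSO2Na, Pd(PPh3)4 cat., THF–MeOH) to give (2S,6E,10E)-2,6,10-trimethyl-12-(phenylsulfonyl)dodeca-6,10-dien-1-ol F3. The dianion of F3 (n-BuLi 2.1 equiv, THF–HMPA, −78 °C) is alkylated with 5 to give (2S,6E,10E)-13-(furan-3-yl)-2,6,10-trimethyl-12-(phenylsulfonyl)trideca-6,10-dien-1-ol F4 (mixture at C-12), and reductive desulfonylation [PdCl2(dppp) cat., LiBHEt3, THF, 0 °C] comes back at 8.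

Further compounds
F1 | step 8 | methyl (2E,4S,8E,12E)-2-bromo-15-(furan-3-yl)-4,8,12-trimethylpentadeca-2,8,12-trienoate | COC(=O)/C(Br)=C\[C@@H](C)CCC/C(C)=C/CC/C(C)=C/CCc1ccoc1
F2 | step 10 | (5E)-5-[(2S,6E,10E)-13-(furan-3-yl)-2,6,10-trimethyltrideca-6,10-dien-1-ylidene]-4-hydroxy-3-methylfuran-2(5H)-one | CC1=C(O)/C(=C\[C@@H](C)CCC/C(C)=C/CC/C(C)=C/CCc2ccoc2)OC1=O
F3 | step 4 | (2S,6E,10E)-2,6,10-trimethyl-12-(phenylsulfonyl)dodeca-6,10-dien-1-ol | OC[C@@H](C)CCC/C(C)=C/CC/C(C)=C/CS(=O)(=O)c1ccccc1
F4 | step 4 | (2S,6E,10E)-13-(furan-3-yl)-2,6,10-trimethyl-12-(phenylsulfonyl)trideca-6,10-dien-1-ol (C-12 epimers) | OC[C@@H](C)CCC/C(C)=C/CC/C(C)=C/C(Cc1ccoc1)S(=O)(=O)c1ccccc1
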